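The runs stem from a simulated flask from invented constants; noise was put on by code.

in all of them: precatalyst 0.45 mM
- dusk: left-handed substrate 5 mM; right-handed substrate 5 mM; coupling partner 40 mM (fed, over 80 s); run made earlier; the fed solution adds 0.20 times the starting volume
- midnight: left-handed substrate 7.5 mM; right-handed substrate 7.5 mM; coupling partner 40 mM (fed, over 80 s); run made earlier; the fed solution adds 0.20 times the starting volume
- dawn: left-handed substrate 10 mM; right-handed substrate 10 mM; coupling partner 60 mM (fed, over 80 s); run made earlier; the fed solution adds 0.20 times the starting volume
- flask: left-handed substrate 10 mM; right-handed substrate 10 mM; coupling partner 40.0 mM (fed, over 80 s); the fed solution adds 0.20 times the starting volume; time 2.5 min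

| run | time / min | left-handed product / % | right-handed product / % |
|---|---|---|---|
| dusk | 0.200 | 0.5 | 0 |
| dusk | 0.667 | 5.7 | 2.2 |
| dusk | 1.00 | 13.8 | 7.3 |
| dusk | 1.50 | 29.8 | 15.9 |
| dusk | 2.50 | 50.9 | 26.3 |
| dusk | 3.00 | 57.3 | 29.5 |
| midnight | 0.250 | 0.6 | 0.3 |
| midnight | 0.417 | 1.3 | 0.8 |
| midnight | 0.667 | 5.2 | 2.2 |
| midnight | 1.00 | 13.2 | 6.2 |
| midnight | 2.00 | 41.3 | 22.0 |
| midnight | 3.00 | 56.0 | 29.7 |
| dawn | 0.250 | 0.9 | 0.2 |
| dawn | 0.833 | 12.9 | 6.8 |
| dawn | 1.33 | 31.9 | 16.9 |
| dawn | 2.00 | 50.0 | 25.6 |
| dawn | 3.00 | 60.8 | 32.5 |

(scatter of a reading: 0.5 percentage points)

- catalyst is single-handed; left-handed substrate and right-handed substrate are mirror images of each other, charged as a racemate, each of them at the stated concentration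
- amounts are per litre of the starting volume; all of the dose is in the solution fed
- an excess is the difference of the two amounts in percent of their sum
- an excess is below zero if the other one leads

- left-handed product and right-handed product together, in percent of the left-handed substrate and right-handed substrate charged together, at 2.5 min
- excess of left-handed product over right-handed product in the product at 2.5 min
- whether the exchange between left-handed substrate and right-handed substrate keeps pace with the reaction: how far the product's excess at 2.5 min gets from its value without exchange to its value with instant exchange (above 80 % keeps pace, below 20 % hardly takes part, else lags behind)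

Time enters this dynamic kinetic resolution through two spans: τ_r, the mean life of substrate against reaction, and τ_x, the time in which exchange evens out the two substrates. Exchange does run: left-handed product reaches 60.8 % in the dawn run, above the 50 % of the charge that was left-handed.

We replace the curved course by a steady mean loss. The substrates then differ by a lag e·τ_x/τ_r, where e is the product's excess, and the product's excess falls by that lag times (1 − e·e).

Midnight has the flask's feed of coupling partner, so we take the midpoint of its totals at 2.00 min and 3.00 min:

y = 74.5 %, τ_r = t/ln(1/(1 − y)) = 1.83 min

In the dawn run, the product up to 1.33 min has excess e_a, and the product formed after it has excess e_b: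

e_a = 30.7 %, e_b = 29.9 %

With dawn's own mean life τ_d = 1.11 min:

τ_x = τ_d (e_a − e_b)/[e_a (1 − e_a·e_a)] = 0.0339 min

This is a reading: the difference 0.80 percentage points carries a scatter of 2.7 points. Twice that scatter allows 0.247 min, still shorter than τ_r.

We take τ_x from the dawn run and τ_r for the flask, assuming that exchange runs alike in both. Our carried quantity is the lag ratio ρ = τ_x/τ_r:

ρ = 0.0185

So we expect the flask's excess near 30.2 %, with exchange keeping pace. The forecast says 74 %, a little below our yield, and 31 %, a little above our excess, and also “exchange keeps pace”.

The flask gives 73.4 % and 31.5 %, so exchange keeps pace, 92 % of the way to the value with instant exchange.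

coupling partner + catalyst + left-handed substrate → catalyst + left-handed product (k = 4670 M⁻² s⁻¹); coupling partner + catalyst + right-handed substrate → catalyst + right-handed product (k = 2360 M⁻² s⁻¹); left-handed substrate ⇌ right-handed substrate (k = 0.109 s⁻¹); precatalyst → catalyst (k = 0.00875 s⁻¹); catalyst ⇌ dormant form (K = 0.610, k = 0.0265 s⁻¹) At 2.50 min the flask's excess of right-handed substrate over left-handed substrate, among what is left of the two, is 1.96 %. The same flask with 1.1 mM of precatalyst gives a yield of 93.4 %, so its mean life is 0.920 min and its lag ratio 0.0369; that puts its excess near 29.7 %, and it gives 30.4 %.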